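**Strategy.** The 14-membered ring is closed at the bond between C2, the CH of the ester-bearing ring alkene, and C3, the dienone carbonyl carbon (ring numbering: C1 carries CO2Me; C3, C10, C13 are the ketones; C12 carries isopropyl). The ring unit C1(CO2Me)=C2–C3(=O) is a dehydrated β-hydroxy ketone and therefore a masked 2-isoxazoline. An intramolecular nitrile oxide cycloaddition of an open-chain dienyl nitrile oxide (future C3) onto a 2-alkylacrylate (C1=C2) forms C2–C3, closes the carbocycle and installs the masked enone in one operation. The acyclic oxime precursor holds the (Z)-C8=C9 enone, the (E)-C4=C5 alkene and the (R)-C12 centre set by Evans alkylation.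

Key step: step 13

Remark on the chemistry: the C13 carbinol (made in step 8) and the isoxazoline carbon C1 (made in step 13) are carried as epimer mixtures. Both centres are erased later (steps 17 and 15), so their SMILES carry no stereo label. Target ring numbering is used for all intermediates.

**Route**

Step 1
Reactants: 1 geraniol
Product: 2 geranyl 4-methoxybenzyl ether
Conditions: NaH, 4-methoxybenzyl chloride, Bu4NI (cat.), THF/DMF, 0 to 23 °C
Reagents that add atoms: 4-methoxybenzyl chloride, COc1ccc(CCl)cc1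
Why: Williamson etherification of the allylic alkoxide; the PMB ether should survive t-BuLi and be removable oxidatively in step 10.

Step 2
Reactants: 2 geranyl 4-methoxybenzyl ether
Product: 3 (4E)-6-(4-methoxybenzyloxy)-4-methylhex-4-enal
Conditions: O3 (1 equiv), pyridine, CH2Cl2, −78 °C; then Me2S
Reagents that add atoms: ozone, [O-][O+]=O
Why: Chemoselective ozonolysis; the electron-rich isopropylidene alkene should react before the alkene deactivated by the allylic ether oxygen, and reductive work-up gives the aldehyde.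

Step 3
Reactants: 3 (4E)-6-(4-methoxybenzyloxy)-4-methylhex-4-enal; 4 ethyltriphenylphosphonium iodide
Product: 8 (2E,6Z)-7-iodo-3-methylocta-2,6-dienyl 4-methoxybenzyl ether, via ethylidenetriphenylphosphorane 5 (not isolated), via (1-iodoethyl)triphenylphosphonium iodide 6 (not isolated), via (1-iodoethylidene)triphenylphosphorane 7 (not isolated)
Conditions: n-BuLi, THF, 0 °C; I2, −78 °C; NaN(SiMe3)2, −20 °C; then 3, −78 to −20 °C
Reagents that add atoms: iodine, II
Why: Stork–Zhao-type α-iodoethylidene Wittig olefination; the non-stabilised iodo ylide should give the (Z)-2-iodoalkene under kinetic control, which fixes the future C8=C9 geometry.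

Step 4
Reactants: 9 (4R)-4-benzyl-3-(3-methylbutanoyl)-1,3-oxazolidin-2-one; 10 tert-butyl bromoacetate
Product: 12 tert-butyl (3R)-3-[(4R)-4-benzyl-2-oxo-oxazolidine-3-carbonyl]-4-methylpentanoate, via sodium (Z)-enolate 11 (not isolated)
Conditions: NaN(SiMe3)2, THF, −78 °C; then 10, −78 to −40 °C
Reagents that add atoms: none
Why: Evans asymmetric alkylation; the chelated (Z)-enolate is alkylated on the face opposite the benzyl group, which sets the isopropyl-bearing centre (future C12) as R.

Step 5
Reactants: 12 alkylated imide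
Product: 14 (4R)-4-(propan-2-yl)oxolan-2-one, via tert-butyl (3R)-3-(hydroxymethyl)-4-methylpentanoate 13 (not isolated)
Conditions: LiBH4, MeOH (1 equiv), Et2O, 0 °C; aqueous work-up; then TFA, CH2Cl2, 23 °C
Reagents that add atoms: none
Why: Reductive removal of the auxiliary (the imide carbonyl is reduced in preference to the tert-butyl ester), then acid-mediated lactonisation with loss of isobutene; the stereocentre is not enolisable under either condition.

Step 6
Reactants: 8 (Z)-vinyl iodide; 14 (4R)-4-(propan-2-yl)oxolan-2-one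
Product: 16 (2R,5Z,9E)-1-hydroxy-11-(4-methoxybenzyloxy)-5,9-dimethyl-2-(propan-2-yl)undeca-5,9-dien-4-one, via vinyllithium 15 (not isolated)
Conditions: t-BuLi (2.1 equiv), Et2O, −78 °C; then 14, −78 °C; aq. NH4Cl
Reagents that add atoms: none
Why: Iodine–lithium exchange with retention of alkene geometry, then acylation of the vinyllithium by the γ-lactone; single addition is expected because the tetrahedral lithium lactolate persists at −78 °C. This forms the C9–C10 bond of the (Z)-enone and frees the C13 hydroxymethyl.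

Step 7
Reactants: 16 hydroxy enone
Product: 17 (2R,5Z,9E)-11-(4-methoxybenzyloxy)-5,9-dimethyl-4-oxo-2-(propan-2-yl)undeca-5,9-dienal
Conditions: Dess–Martin periodinane, NaHCO3, CH2Cl2, 0 to 23 °C
Reagents that add atoms: none
Why: Dess–Martin oxidation of the primary alcohol; the buffered neutral medium should spare the α-stereocentre (C12) of the new aldehyde and the (Z)-enone.

Step 8
Reactants: 17 keto aldehyde; 18 methyl 2-(bromomethyl)prop-2-enoate
Product: 20 methyl 4-hydroxy-2-methylidene-7-oxo tetradecadienoate (C13 carbinol epimers), via allylzinc bromide 19 (not isolated)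
Conditions: Zn dust, THF/sat. aq. NH4Cl, 0 to 23 °C
Reagents that add atoms: none
Why: Zinc Barbier allylation with the 2-(methoxycarbonyl)allyl reagent, selective for the aldehyde over the hindered enone ketone; it forms C13–C14 and brings in C14, C1, C2 and the ester. The new carbinol centre is formed unselectively and becomes the C13 ketone in step 17.

Step 9
Reactants: 20 hydroxy ester
Product: 21 C13 triethylsilyl ether of 20
Conditions: Et3SiOTf, 2,6-lutidine, CH2Cl2, −78 °C
Reagents that add atoms: triethylsilyl trifluoromethanesulfonate, CC[Si](CC)(CC)OS(=O)(=O)C(F)(F)F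
Why: Silylation of the hindered secondary alcohol; the ether blocks lactonisation onto the ester and keeps C14–H non-acidic, so that the later dehydration can only go towards C2.

Step 10
Reactants: 21 silyl ether
Product: 22 C3 allylic alcohol
Conditions: DDQ, CH2Cl2/pH 7 phosphate buffer, 0 °C
Reagents that add atoms: none
Why: Oxidative cleavage of the PMB ether by benzylic hydride abstraction and hydrolysis; the buffered medium should spare the silyl ether and the alkenes.

Step 11
Reactants: 22 allylic alcohol
Product: 23 (E)-enal at C3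
Conditions: MnO2, CH2Cl2, 23 °C
Reagents that add atoms: none
Why: MnO2 oxidation, selective for the allylic alcohol, with retention of the C4=C5 geometry.

Step 12
Reactants: 23 enal
Product: 24 aldoxime at C3
Conditions: NH2OH·HCl (1.1 equiv), NaOAc, MeOH, 0 °C
Reagents that add atoms: hydroxylamine hydrochloride, NO.Cl
Why: Oxime condensation; the aldehyde should react far faster than the conjugated ketone or than aza-Michael addition to the 2-substituted acrylate.

Step 13
Reactants: 24 aldoxime
Product: 27 bridged isoxazoline macrocycle (C1 epimers), via hydroximoyl chloride 25 (not isolated), via nitrile oxide 26 (not isolated)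
Conditions: NCS, pyridine (cat.), CHCl3, 0 to 23 °C; then syringe-pump addition to Et3N, CH2Cl2, 40 °C, 0.002 M
Reagents that add atoms: none
Why: NCS chlorinates the aldoxime to the hydroximoyl chloride, Et3N eliminates HCl, and the resulting α,β-unsaturated nitrile oxide adds in a concerted [3+2] cycloaddition across the C1=C2 methylidene of the 2-alkylacrylate, forming the C2–C3 and C1–O bonds. The closest known reaction type is the intramolecular nitrile oxide–alkene cycloaddition used for macrocyclisation. Two rings close at once: the 14-membered carbocycle, with both alkene carbons inside the new ring (endo mode), and the five-membered 2-isoxazoline, giving a bridged bicyclo[11.2.1] skeleton. The new quaternary stereocentre at C1 needs no control because step 15 removes it, and C12 is untouched. The step needs regioselectivity (carbon to the CH2 terminus, oxygen to the ester-bearing carbon), which the 1,1-disubstituted electron-poor alkene secures, and chemoselectivity over the trisubstituted C8=C9 enone, secured by its low dipolarophilicity and by the E geometry of C4=C5, which a six-membered ring cannot span. High dilution is required to suppress dimerisation of the nitrile oxide to the furoxan.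

Step 14
Reactants: 27 isoxazoline macrocycle
Product: 29 monocyclic β-hydroxy ketone (C1 tertiary alcohol), via β-hydroxy imine 28 (not isolated)
Conditions: Mo(CO)6, MeCN/H2O (15:1), 80 °C
Reagents that add atoms: water, O
Why: Reductive N–O cleavage of the 2-isoxazoline by Mo(CO)6, then hydrolysis of the β-hydroxy imine in situ; this unmasks the C3 ketone and should leave the alkenes, the ester and the silyl ether untouched.

Step 15
Reactants: 29 β-hydroxy ketone
Product: 31 (1E)-enedione silyl ether, via C1 trifluoroacetate 30 (not isolated)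
Conditions: (CF3CO)2O, Et3N, DMAP (cat.), CH2Cl2, 0 to 23 °C
Reagents that add atoms: none
Why: Acylation of the tertiary alcohol and E1cB elimination through the C3 ketone enolate; only C2–H is acidic next to C1 because C13 is still a silyl ether. The thermodynamically preferred geometry, with the ester trans to the C3 acyl group, is expected.

Step 16
Reactants: 31 enedione silyl ether
Product: 32 C13 alcohol
Conditions: HF·pyridine, pyridine, THF, 0 °C
Reagents that add atoms: none
Why: Buffered fluoride desilylation; the alcohol is carried straight into step 17 to avoid lactonisation onto the methyl ester.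

Step 17
Reactants: 32 C13 alcohol
Product: 33 methyl sarcoate
Conditions: Dess–Martin periodinane, NaHCO3, CH2Cl2, 0 to 23 °C
Reagents that add atoms: none
Why: Dess–Martin oxidation under neutral buffered conditions should form the C13 ketone without enolising the now doubly activated C14 methylene or the C12 stereocentre.

**Compound list**

1 | geraniol, (2E)-3,7-dimethylocta-2,6-dien-1-ol | CC(C)=CCC/C(C)=C/CO | starting material
2 | 1-({[(2E)-3,7-dimethylocta-2,6-dien-1-yl]oxy}methyl)-4-methoxybenzene | CC(C)=CCC/C(C)=C/COCc1ccc(OC)cc1 | intermediate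
3 | (4E)-6-[(4-methoxyphenyl)methoxy]-4-methylhex-4-enal | O=CCC/C(C)=C/COCc1ccc(OC)cc1 | intermediate
4 | ethyltriphenylphosphonium iodide | CC[P+](c1ccccc1)(c1ccccc1)c1ccccc1.[I-] | starting material
5 | ethylidenetriphenylphosphorane | CC=P(c1ccccc1)(c1ccccc1)c1ccccc1 | intermediate (not isolated)
6 | (1-iodoethyl)triphenylphosphonium iodide | CC(I)[P+](c1ccccc1)(c1ccccc1)c1ccccc1.[I-] | intermediate (not isolated)
7 | (1-iodoethylidene)triphenylphosphorane | CC(I)=P(c1ccccc1)(c1ccccc1)c1ccccc1 | intermediate (not isolated)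
8 | 1-({[(2E,6Z)-7-iodo-3-methylocta-2,6-dien-1-yl]oxy}methyl)-4-methoxybenzene | C/C(I)=C/CC/C(C)=C/COCc1ccc(OC)cc1 | intermediate
9 | (4R)-4-benzyl-3-(3-methylbutanoyl)-1,3-oxazolidin-2-one | CC(C)CC(=O)N1C(=O)OC[C@H]1Cc1ccccc1 | starting material
10 | tert-butyl bromoacetate | CC(C)(C)OC(=O)CBr | starting material
11 | sodium (Z)-enolate of 9 | CC(C)/C=C(\[O-])N1C(=O)OC[C@H]1Cc1ccccc1.[Na+] | intermediate (not isolated)
12 | tert-butyl (3R)-3-{[(4R)-4-benzyl-2-oxo-1,3-oxazolidin-3-yl]carbonyl}-4-methylpentanoate | CC(C)[C@@H](CC(=O)OC(C)(C)C)C(=O)N1C(=O)OC[C@H]1Cc1ccccc1 | intermediate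
13 | tert-butyl (3R)-3-(hydroxymethyl)-4-methylpentanoate | CC(C)[C@@H](CC(=O)OC(C)(C)C)CO | intermediate (not isolated)
14 | (4R)-4-(propan-2-yl)oxolan-2-one | CC(C)[C@@H]1COC(=O)C1 | intermediate
15 | {(2E,6E)-8-[(4-methoxyphenyl)methoxy]-6-methylocta-2,6-dien-2-yl}lithium (lithium in place of the iodine of 8, geometry retained) | C/C([Li])=C/CC/C(C)=C/COCc1ccc(OC)cc1 | intermediate (not isolated)
16 | (2R,5Z,9E)-1-hydroxy-11-[(4-methoxyphenyl)methoxy]-5,9-dimethyl-2-(propan-2-yl)undeca-5,9-dien-4-one | CC(C)[C@@H](CC(=O)/C(C)=C\CC/C(C)=C/COCc1ccc(OC)cc1)CO | intermediate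
17 | (2R,5Z,9E)-11-[(4-methoxyphenyl)methoxy]-5,9-dimethyl-4-oxo-2-(propan-2-yl)undeca-5,9-dienal | CC(C)[C@@H](CC(=O)/C(C)=C\CC/C(C)=C/COCc1ccc(OC)cc1)C=O | intermediate
18 | methyl 2-(bromomethyl)prop-2-enoate | C=C(CBr)C(=O)OC | starting material
19 | bromo[2-(methoxycarbonyl)prop-2-en-1-yl]zinc | C=C(C[Zn]Br)C(=O)OC | intermediate (not isolated)
20 | methyl (5R,8Z,12E)-4-hydroxy-14-[(4-methoxyphenyl)methoxy]-8,12-dimethyl-2-methylidene-7-oxo-5-(propan-2-yl)tetradeca-8,12-dienoate (both C4 epimers) | COC(=O)C(=C)CC(O)[C@@H](C(C)C)CC(=O)/C(C)=C\CC/C(C)=C/COCc1ccc(OC)cc1 | intermediate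
21 | methyl (5R,8Z,12E)-14-[(4-methoxyphenyl)methoxy]-8,12-dimethyl-2-methylidene-7-oxo-5-(propan-2-yl)-4-[(triethylsilyl)oxy]tetradeca-8,12-dienoate | COC(=O)C(=C)CC(O[Si](CC)(CC)CC)[C@@H](C(C)C)CC(=O)/C(C)=C\CC/C(C)=C/COCc1ccc(OC)cc1 | intermediate
22 | methyl (5R,8Z,12E)-14-hydroxy-8,12-dimethyl-2-methylidene-7-oxo-5-(propan-2-yl)-4-[(triethylsilyl)oxy]tetradeca-8,12-dienoate | COC(=O)C(=C)CC(O[Si](CC)(CC)CC)[C@@H](C(C)C)CC(=O)/C(C)=C\CC/C(C)=C/CO | intermediate
23 | methyl (5R,8Z,12E)-8,12-dimethyl-2-methylidene-7,14-dioxo-5-(propan-2-yl)-4-[(triethylsilyl)oxy]tetradeca-8,12-dienoate | COC(=O)C(=C)CC(O[Si](CC)(CC)CC)[C@@H](C(C)C)CC(=O)/C(C)=C\CC/C(C)=C/C=O | intermediate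
24 | methyl (5R,8Z,12E)-14-(hydroxyimino)-8,12-dimethyl-2-methylidene-7-oxo-5-(propan-2-yl)-4-[(triethylsilyl)oxy]tetradeca-8,12-dienoate | COC(=O)C(=C)CC(O[Si](CC)(CC)CC)[C@@H](C(C)C)CC(=O)/C(C)=C\CC/C(C)=C/C=NO | intermediate
25 | hydroximoyl chloride of 24 (14-chloro-14-hydroxyimino) | COC(=O)C(=C)CC(O[Si](CC)(CC)CC)[C@@H](C(C)C)CC(=O)/C(C)=C\CC/C(C)=C/C(Cl)=NO | intermediate (not isolated)
26 | nitrile oxide derived from 25 (C≡N–O at the former oxime carbon) | COC(=O)C(=C)CC(O[Si](CC)(CC)CC)[C@@H](C(C)C)CC(=O)/C(C)=C\CC/C(C)=C/C#[N+][O-] | intermediate (not isolated)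
27 | methyl (2E,6Z,10R)-3,7-dimethyl-8-oxo-10-(propan-2-yl)-11-[(triethylsilyl)oxy]-14-oxa-15-azabicyclo[11.2.1]hexadeca-1(15),2,6-triene-13-carboxylate (epimers at C11 and C13 of this name) | COC(=O)C12CC(=NO1)/C=C(\C)CC/C=C(/C)C(=O)C[C@H](C(C)C)C(O[Si](CC)(CC)CC)C2 | intermediate
28 | methyl (4E,8Z,12R)-1-hydroxy-3-imino-5,9-dimethyl-10-oxo-12-(propan-2-yl)-13-[(triethylsilyl)oxy]cyclotetradeca-4,8-diene-1-carboxylate | COC(=O)C1(O)CC(=N)/C=C(\C)CC/C=C(/C)C(=O)C[C@H](C(C)C)C(O[Si](CC)(CC)CC)C1 | intermediate (not isolated)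
29 | methyl (4E,8Z,12R)-1-hydroxy-5,9-dimethyl-3,10-dioxo-12-(propan-2-yl)-13-[(triethylsilyl)oxy]cyclotetradeca-4,8-diene-1-carboxylate | COC(=O)C1(O)CC(=O)/C=C(\C)CC/C=C(/C)C(=O)C[C@H](C(C)C)C(O[Si](CC)(CC)CC)C1 | intermediate
30 | C1 trifluoroacetate of 29 | COC(=O)C1(OC(=O)C(F)(F)F)CC(=O)/C=C(\C)CC/C=C(/C)C(=O)C[C@H](C(C)C)C(O[Si](CC)(CC)CC)C1 | intermediate (not isolated)
31 | methyl (1E,4E,8Z,12R)-5,9-dimethyl-3,10-dioxo-12-(propan-2-yl)-13-[(triethylsilyl)oxy]cyclotetradeca-1,4,8-triene-1-carboxylate | COC(=O)/C1=C/C(=O)/C=C(\C)CC/C=C(/C)C(=O)C[C@H](C(C)C)C(O[Si](CC)(CC)CC)C1 | intermediate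
32 | methyl (1E,4E,8Z,12R)-13-hydroxy-5,9-dimethyl-3,10-dioxo-12-(propan-2-yl)cyclotetradeca-1,4,8-triene-1-carboxylate | COC(=O)/C1=C/C(=O)/C=C(\C)CC/C=C(/C)C(=O)C[C@H](C(C)C)C(O)C1 | intermediate
33 | methyl sarcoate, methyl (1E,4E,8Z,12R)-5,9-dimethyl-3,10,13-trioxo-12-(propan-2-yl)cyclotetradeca-1,4,8-triene-1-carboxylate | COC(=O)/C1=C/C(=O)/C=C(\C)CC/C=C(/C)C(=O)C[C@H](C(C)C)C(=O)C1 | target

**Step count and risks**

Total step count: 17. Longest linear sequence: 15 steps (steps 1–3, then 6–17).

Steps most likely to fail: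

Step 13 (key macrocyclisation). The conjugated nitrile oxide may dimerise to the furoxan or oligomerise faster than the entropically slow 14-membered ring closure. The fallback sets out from alcohol 22 and returns at isoxazoline 27; it closes the same C2–C3 bond with a silyl nitronate, which cannot dimerise. Alcohol 22 is converted with CBr4/PPh3 into the allylic bromide F1. NaNO2 (urea, DMF) then gives the primary allylic nitro compound F2. Me3SiCl/Et3N in benzene at high dilution gives the silyl nitronate F3, which should cycloadd across the acrylate to the N-silyloxy isoxazolidine F4. Catalytic TsOH then eliminates trimethylsilanol and gives 27.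

Step 14 (N–O cleavage). The tertiary β-hydroxy ketone may undergo retro-aldol ring cleavage, or the hot molybdenum reagent may reduce or isomerise the enones. The fallback sets out from 27 and returns at 31, bypassing 29; it is a non-reductive opening. DBU (toluene, 60 °C) removes a C2 proton of the isoxazoline and expels the oximate oxygen from C1 (E1cB) to give the α,β-unsaturated oxime F5. Transoximation with aqueous glyoxylic acid then frees the C3 ketone and gives 31.

Step 6 (lactone acylation). A second vinyllithium may add to the ketone released when the lactolate opens, or the Z geometry may erode in the vinyllithium. The fallback sets out from lactone 14 and returns at 16. Lactone 14 is opened with MeNHOMe·HCl/AlMe3 to the hydroxy Weinreb amide F6. Silylation (Et3SiCl, imidazole) gives the silyl ether F7, which acylates vinyllithium 15 through a chelated tetrahedral intermediate that blocks over-addition, giving the silyl-protected enone F8. HF·pyridine then gives 16.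

Further compounds
F1 | step 13 | allylic bromide from 22 (Br in place of the C3 hydroxyl) | COC(=O)C(=C)CC(O[Si](CC)(CC)CC)[C@@H](C(C)C)CC(=O)/C(C)=C\CC/C(C)=C/CBr
F2 | step 13 | primary allylic nitro compound | COC(=O)C(=C)CC(O[Si](CC)(CC)CC)[C@@H](C(C)C)CC(=O)/C(C)=C\CC/C(C)=C/C[N+](=O)[O-]
F3 | step 13 | trimethylsilyl nitronate of F2 | COC(=O)C(=C)CC(O[Si](CC)(CC)CC)[C@@H](C(C)C)CC(=O)/C(C)=C\CC/C(C)=C/C=[N+]([O-])O[Si](C)(C)C
F4 | step 13 | bridged N-(trimethylsilyloxy)isoxazolidine macrocycle | COC(=O)C12CC(N(O[Si](C)(C)C)O1)/C=C(\C)CC/C=C(/C)C(=O)C[C@H](C(C)C)C(O[Si](CC)(CC)CC)C2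
F5 | step 14 | C3 oxime of enedione silyl ether 31 | COC(=O)/C1=C/C(=NO)/C=C(\C)CC/C=C(/C)C(=O)C[C@H](C(C)C)C(O[Si](CC)(CC)CC)C1
F6 | step 6 | (3R)-3-(hydroxymethyl)-N-methoxy-N,4-dimethylpentanamide | CC(C)[C@@H](CC(=O)N(C)OC)CO
F7 | step 6 | triethylsilyl ether of F6 | CC(C)[C@@H](CC(=O)N(C)OC)CO[Si](CC)(CC)CC
F8 | step 6 | triethylsilyl ether of hydroxy enone 16 | CC(C)[C@@H](CC(=O)/C(C)=C\CC/C(C)=C/COCc1ccc(OC)cc1)CO[Si](CC)(CC)CC
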